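Readings and results are simulated on assumed constants; noise was put on by code.

| setting | alder | flask |
|---|---|---|
| substrate | 0.55 M (fed, over 80 s) | 0.55 M (fed, over 80 s) |
| partner | 0.33 M | 0.330 M |
| free catalyst | 38 mM | 38 mM |
| added ligand | 21 mM | 21 mM |
| remark | the very flask that is asked about, followed so far; the fed solution adds 0.25 times the starting volume | the fed solution adds 0.25 times the starting volume |
| time |  | 8.0 min |

alder run (percent of the substrate charged)

| time / s | product / % | substrate / % |
|---|---|---|
| 25.0 | 4.2 | 24.0 |
| 50.0 | 14.1 | 44.3 |
| 80.0 | 25.6 | 70.8 |
| 90.0 | 29.2 | 65.7 |

(standard deviation of a reading: 0.5 percentage points)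

- percentages count the substrate that a species holds: one resting dimer counts as two
- every charge counts on the volume at the start, and the solution that is fed holds the whole dose
- the earlier runs were read with a standard deviation of 0.5 percentage points
- percentages count the whole charge, also what has not yet gone in

- concentration of product at 8.0 min, in M
- concentration of substrate at 8.0 min, in M
- concentration of resting dimer at 8.0 min, in M

1. The charges are 0.330 M of partner against 0.55 M of substrate, both on the starting volume, so partner is less. Taking one partner per product, we treat it as the limiting reagent.
2. The feed stretches the volume by a factor 1.25, so the partner charge allows at most 0.264 M of product, the ceiling.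
3. Now the question turned round: for product to stop short of the ceiling at 8.0 min, the mean use of partner would have to stay below 0.688 mM s⁻¹.
4. The alder run, this same flask followed so far, gained product at 2.08 mM s⁻¹ between 50.0 s and 90.0 s, faster than that by a factor 3.02.
5. At that steady rate, partner would last 2.65 min. That is our early end.
6. For the late end, we let the rate fall in step with [partner]. Then 4.88 % of the partner stays at 8.0 min, and our estimate of product is 0.251 M. We commit to product just under the ceiling.
7. The forecast gives [product] 0.261 M, [substrate] 0.159 M and [resting dimer] 0.0092 M; of partner it says “it should be essentially gone well before 480 s”.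

    substrate + free catalyst → catalyst intermediate A (k = 1.02 M⁻¹ s⁻¹)
    partner + catalyst intermediate A → catalyst intermediate B (k = 8.06 M⁻¹ s⁻¹)
    catalyst intermediate B → free catalyst + product (k = 0.252 s⁻¹)
    2 catalyst intermediate A ⇌ resting dimer, settled at all times (K = 3060 M⁻¹)
    free catalyst + added ligand ⇌ idle complex (K = 140 M⁻¹, k = 0.788 M⁻¹ s⁻¹)

The flask gives [product] 0.264 M against the ceiling of 0.264 M, [substrate] 0.148 M and [resting dimer] 0.0130 M, which is more than the forecast's 0.0092 M. Catalyst intermediate B was turning into product while partner was there: half of that turnover up to the asked time was done by 1.56 min, and partner fell to 7.36 % of its charge at 4.00 min. At 8.00 min partner stood at 0.165 % and product at 59.9 % of the substrate charged. The neighbour charged with 0.94 M of substrate has the same ceiling of 0.264 M and gives 0.264 M, which is 35.1 % of its larger charge.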